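Place the flask between the two runs that share its reagent equivalents, then take their midpoint.

| setting | Saturday's | Wednesday's | Sunday's | flask |
|---|---|---|---|---|
| substrate | 0.50 M | 2 M | 1 M | 1.0 M |
| reagent in the second phase | 0.80 equiv | 0.80 equiv | 1.6 equiv | 0.800 equiv |
| remark | run made earlier | run made earlier | run made earlier |  |
| time |  |  |  | 12 min |
| volume of the second phase over the first |  |  |  | 1.0 |

| run | time / min | target / % | substrate / % |
|---|---|---|---|
| Saturday's | 1.50 | 9.0 | 80.2 |
| Saturday's | 3.00 | 19.8 | 64.7 |
| Saturday's | 5.00 | 27.4 | 49.2 |
| Saturday's | 6.00 | 31.3 | 43.7 |
| Saturday's | 8.00 | 34.6 | 35.0 |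
| Saturday's | 10.0 | 36.6 | 29.2 |
| Saturday's | 12.0 | 38.3 | 24.7 |
| Wednesday's | 1.50 | 18.9 | 54.5 |
| Wednesday's | 3.00 | 32.2 | 31.9 |
| Wednesday's | 5.00 | 40.4 | 17.5 |
| Wednesday's | 6.00 | 41.9 | 13.3 |
| Wednesday's | 8.00 | 43.4 | 7.8 |
| Wednesday's | 10.0 | 44.2 | 6.1 |
| Wednesday's | 12.0 | 43.2 | 2.9 |
| Sunday's | 2.50 | 41.7 | 39.4 |
| Sunday's | 5.00 | 57.9 | 14.4 |
| Sunday's | 8.00 | 61.0 | 5.0 |
| Sunday's | 10.0 | 60.2 | 2.4 |
| Sunday's | 12.0 | 58.1 | 0.5 |

(readings scatter by 0.5 percentage points)

- in the second phase: reagent in the second phase; everything else is in the first
- charges count per volume of the first phase; a concentration in a rate is the amount of a species over the volume of its own phase; every rate counts per litre of the first phase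
- what was read earlier has a scatter of 0.5 percentage points, one standard deviation
- the earlier runs hold the two phases in the same ratio of volumes as the flask asked about

- midnight: doubling the amount of reagent in the second phase, all else as stated
- dawn: doubling the transfer coefficient of the reagent in the second phase, all else as stated

* how much target there is at 12 min, in percent of the substrate charged
* the change that raises the amount of target at 12 min, in percent of the substrate charged most ("none" if none brings more than 2 percentage points) (midnight / dawn / none)
* amount of target at 12 min, in percent of the substrate charged, after midnight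

The rule of thumb, at fixed equivalents and a fixed time, takes equal factors in c(substrate) to move the target by equal steps. Saturday's c(substrate) lies a factor 2.00 below the flask's and Wednesday's a factor 2.00 above it, so the two ends join at the mean of their target readings at 12 min. This midpoint yield is 40.8%.

The rule joins two runs a factor 4.00 apart in c(substrate) and holds the equivalents fixed, so it does not cross to other equivalents: Sunday's equivalents of reagent are twice the flask's at the same c(substrate), and Sunday's target at 12 min reads 1.42 times the midpoint yield. Midnight turns the flask's reagent in the second phase, 0.800 equiv, into 1.6 equiv at 1 M, which is Sunday's recipe, so Sunday's reading of 58.1% stands for it. That reading stands 17 percentage points above the midpoint yield, and the recipes name no change of transfer, so this reckoning commits to the midpoint yield and to midnight.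

The forecast gives 40%, a little lower than the midpoint yield, then midnight as best with 58.2%, on the grounds that “Midnight is exactly Sunday's run”.

The flask gives 42.5%, and 58.3% after midnight, a gain of 16 points against 2.6 points for dawn.

    reagent in the reaction phase ⇌ reagent in the second phase, rate k1*([reagent in the reaction phase] - [reagent in the second phase]/K1) per volume of the first phase (partition coefficient = 1.90, kL = 0.720 min⁻¹)
    substrate + reagent in the reaction phase → target (k = 1.30 L mol⁻¹ min⁻¹)
    target ⇌ isomer of the product (K = 0.590, k = 0.0500 min⁻¹)
    2 substrate → homo dimer (k = 0.0740 L mol⁻¹ min⁻¹)

The midpoint yield stands 1.7 points below the flask. Taken from the readings at 5.0 min, it gives 33.9% for the flask stopped then, which holds 35.2%. In the flask, half of the homo dimer path's turnover up to 12 min is done by 1.53 min, while the passage of reagent has 56% of its turnover behind it at 2.40 min. At 12.0 min the target path uses substrate 5.6 times as fast as the homo dimer path, with 32.5% of the substrate charged standing as homo dimer, each dimer counted as two.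

The data stem from a simulated flask for substances that don't exist; noise was put on by code.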